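- In a one-step world, substrate + partner → target, and each target takes one partner. Thursday's, Tuesday's, Wednesday's and Friday's each hold 1.47 M of partner, less than their 2.1 M of substrate, so partner is the limiting reagent and the ceiling is 70.0% of the substrate charged.

common to all: substrate 2.1 M

| charge | partner | temperature | remark | time |
|---|---|---|---|---|
| theta | 0.98 M | 55 °C | run made earlier |  |
| gamma | 2.2 M | 98 °C | run made earlier |  |
| Thursday's | 1.47 M | 85 °C |  | 4.0 d |
| Tuesday's | 1.47 M | 60 °C |  | 4.0 d |
| Wednesday's | 1.47 M | 135 °C |  | 4.0 d |
| Friday's | 1.47 M | 110 °C |  | 4.0 d |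

| run | time / d | target / % |
|---|---|---|
| theta | 5.00 | 5.3 |
| theta | 10.0 | 10.0 |
| theta | 12.0 | 13.0 |
| theta | 20.0 | 19.7 |
| gamma | 0.500 | 49.1 |
| gamma | 1.04 | 71.2 |
| gamma | 1.67 | 74.7 |
| gamma | 2.00 | 75.0 |
| gamma | 2.50 | 76.1 |

(scatter of a reading: 1 percentage point)

- the earlier runs were read with a standard deviation of 1 percentage point

* the flask with the highest amount of target, in percent of the substrate charged ("all alike" if they lie within 1.5 percentage points) (Thursday's / Tuesday's / Wednesday's / Friday's / all alike)
* final target, as a percentage of the substrate charged, in Thursday's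
* final target, as a percentage of the substrate charged, in Tuesday's
* final target, as a percentage of the substrate charged, in Wednesday's
* final target, as a percentage of the substrate charged, in Friday's

- The gamma run flattens, with a last reading of 76.1%, which is 1.60 M of target. The one-step count then leaves 0.502 M of substrate and 0.602 M of partner, so that count does not explain the stop, and this reckoning reads it in two ways.
- The first way calls the stop equilibrium, with K = target/(substrate × partner), which gives 5.29 M⁻¹. Carried unchanged to Thursday's charges, K gives 1.21 M of target, or 57.6%, and leaves 17.6% of the partner.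
- The second way supposes that partner is lost by an unseen route and that the flask stops when partner is gone. It uses the partner yield Y, the part of the charged partner that ends as target, read from gamma as 72.6%.
- Carried to Thursday's, Y times the ceiling gives 50.8%, with no partner left by this supposition.
- Thursday's has to climb at 0.127 d⁻¹ on average to get there in 4.0 d. The first slope of the theta run is 0.0106 d⁻¹ and that of the gamma run 0.982 d⁻¹. Thursday's climb is faster than the theta slope and slower than the gamma slope, and its 85 °C lies between those two runs' temperatures.
- Tuesday's, at 60 °C, stands near theta's 55 °C, whose slope over 4.0 d makes 4.24%, so Tuesday's looks short of the ceiling.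
- The two ways part by 6.8 points, and one measurement separates them: Thursday's partner at the end, 17.6% of its charge by the first way and none by the second. This reckoning holds to the second way, which costs one division.
- The forecast names Thursday's, with 54% there, 52% in Friday's, 42% in Wednesday's and 11.5% in Tuesday's. Its 54% lies above the second way and below the first, and it adds: “Thursday's narrowly leads, but this depends on the assumed ΔH.”
- Thursday's holds the most target, 56.4%, ahead of Friday's 49.3%, Wednesday's 40.0% and Tuesday's 8.09%.

    substrate ⇌ tight pair (K = 0.0430, k = 0.200 h⁻¹, Ea = 115 kJ mol⁻¹, ΔH = −20.0 kJ mol⁻¹)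
    tight pair ⇌ loose pair (K = 0.670, k = 33.0 h⁻¹, Ea = 110 kJ mol⁻¹, ΔH = 15.0 kJ mol⁻¹)
    partner + loose pair → isomer of the product (k = 220 M⁻¹ h⁻¹, Ea = 57.0 kJ mol⁻¹)
    partner + tight pair → target (k = 190 M⁻¹ h⁻¹, Ea = 54.0 kJ mol⁻¹)
    partner → decomposed reagent (k = 0.0680 h⁻¹, Ea = 120 kJ mol⁻¹)
    (constants at 110 °C)

- Thursday's partner stands at 0% of its charge after 4.00 d, not the 17.6% of the first way. Thursday's Y comes to 80.6%, higher than gamma's 72.6%. Friday's, with partner at 0%, has a Y of 70.4%.

Readings and results stem from a simulated flask with constants of no real substance.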